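## Retrosynthetic overview

1. The acid is unmasked last from a dioxolane-protected aldehyde; the aryl ether O–CH2 bond comes from a Mitsunobu coupling with purchased umbelliferone.
2. Key disconnection, C5–C11: a sulfur-stabilised hydroxymethyl-carbanion (d1) equivalent adds to the C5 ketone of a 6,6-disubstituted carvone, joining two natively electrophilic carbons; the resulting spiro vinyl epoxide relays its configuration to C5 in a palladium/formate hydrogenolysis.
3. The quaternary centre C6 comes from two successive α′-alkylations of (S)-carvone (methyl first, then the three-carbon chain anti to isopropenyl).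
4. Rings: the cyclohexene ring is taken intact from (S)-carvone and the coumarin from umbelliferone; the only ring formed is the spiro-oxirane (step 3), which is opened again in step 4.

Labels and assumption: target ring carbons are called C1 (CH–isopropenyl), C2 (CH2), C3 (=CH), C4 (=C–Me), C5 (CH–CH2OAr), C6 (quaternary), and the O–CH2 carbon is C11. The target is (1R,5R,6R) in these labels, with isopropenyl, C11 and the C6 methyl on one face and the propanoic chain on the other. Commercial (S)-(+)-carvone of high ee and commercial LiN(i-Pr)2 solution are assumed.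

## Route

Step 1
Reactants: 1 (S)-(+)-carvone
Product: 3 6-methylcarvone (5S)-2,6-dimethyl-5-(prop-1-en-2-yl)cyclohex-2-en-1-one as a C6 epimer mixture in which trans (6R) predominates, via lithium dienolate 2 (not isolated)
Conditions: LiN(i-Pr)2 (1.1 equiv), THF, −78 °C; MeI (2 equiv), −78 → 0 °C
Reagents that add atoms: iodomethane, CI
Why: Kinetic deprotonation at the α′-CH2 gives the cross-conjugated dienolate, which is methylated there by SN2 enolate alkylation; the new C6 centre is an epimer mixture that is erased in step 2, and the carvone stereocentre (the future C1) is not touched.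

Step 2
Reactants: 3 6-methylcarvone; 4 2-(2-bromoethyl)-1,3-dioxolane
Product: 6 (5R,6R)-6-[2-(1,3-dioxolan-2-yl)ethyl]-2,6-dimethyl-5-(prop-1-en-2-yl)cyclohex-2-en-1-one, via lithium enolate 5 (not isolated)
Conditions: LiN(i-Pr)2 (1.2 equiv), THF, −78 → −20 °C; HMPA (3 equiv), Bu4NI (0.2 equiv), 4 (2 equiv), −78 → 23 °C
Reagents that add atoms: none
Why: SN2 alkylation of the tetrasubstituted α′-enolate (both epimers of 3 give the same enolate) occurs on the face opposite the adjacent isopropenyl group, so the chain ends trans and the methyl cis to isopropenyl, which sets the quaternary centre C6; the acetal halide has no acidic β-hydrogen (no E1cB loss of the halide) and gives no ester enolate, so the Michael–Michael bicyclisation that acrylates undergo with carvone enolates cannot occur.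

Step 3
Reactants: 6 the ketone from step 2
Product: 7 (3R,7R,8R)-8-[2-(1,3-dioxolan-2-yl)ethyl]-4,8-dimethyl-7-(prop-1-en-2-yl)-1-oxaspiro[2.5]oct-4-ene (epoxide oxygen cis to the C8 methyl)
Conditions: Me3SI (3 equiv), n-BuLi (2.9 equiv), THF, −10 °C; then 6, −10 → 23 °C
Reagents that add atoms: trimethylsulfonium iodide, C[S+](C)C.[I-]
Why: Corey–Chaykovsky epoxidation, in which dimethylsulfonium methylide acts as a hydroxymethyl-anion (d1) equivalent and bonds the future O–CH2 carbon C11 (formaldehyde level, natively electrophilic) to the electrophilic carbonyl carbon C5 by irreversible 1,2-addition and closure with loss of Me2S; attack is axial and anti to the axial C6 methyl (from the face of the side chain), so C11 enters trans and the oxygen cis to that methyl.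

Step 4
Reactants: 7 the spiro vinyl epoxide
Product: 8 [(1R,5R,6R)-6-[2-(1,3-dioxolan-2-yl)ethyl]-2,6-dimethyl-5-(prop-1-en-2-yl)cyclohex-2-en-1-yl]methanol
Conditions: Pd2(dba)3·CHCl3 (2.5 mol %), n-Bu3P (5 mol %), HCO2H (5 equiv), Et3N (2 equiv), 1,4-dioxane, 23 °C
Reagents that add atoms: none
Why: Tsuji–Shimizu formate hydrogenolysis of an alkenyloxirane: zerovalent palladium ionises the allylic C5–O bond with inversion, and after loss of CO2 hydride is delivered from the metal face to the more substituted allyl terminus C5, so H enters anti to the former C–O bond, C11 swings cis to the C6 methyl and isopropenyl (C5 = R), and the C3=C4 alkene stays unconjugated in place.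

Step 5
Reactants: 8 the homoallylic alcohol; 9 umbelliferone (7-hydroxy-2H-chromen-2-one)
Product: 10 7-{[(1R,5R,6R)-6-[2-(1,3-dioxolan-2-yl)ethyl]-2,6-dimethyl-5-(prop-1-en-2-yl)cyclohex-2-en-1-yl]methoxy}-2H-chromen-2-one
Conditions: 9 (1.5 equiv), PPh3 (2 equiv), DIAD (2 equiv), toluene, 0 → 60 °C
Reagents that add atoms: none
Why: Mitsunobu etherification of the primary alcohol with the acidic coumarin phenol (pKa about 7.8); the reacting carbon is a CH2, so no stereocentre is affected, and the acetal keeps the chain terminus inert.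

Step 6
Reactants: 10 the coumarin ether acetal
Product: 12 3-[(1R,2R,6R)-1,3-dimethyl-2-{[(2-oxo-2H-chromen-7-yl)oxy]methyl}-6-(prop-1-en-2-yl)cyclohex-3-en-1-yl]propanoic acid (CNP0103683.1), via aldehyde 11 (not isolated)
Conditions: HCl (1 M aq., 0.3 equiv), THF/H2O, 40 °C; then t-BuOH, 2-methyl-2-butene (20 equiv), NaH2PO4, NaClO2, 0 → 23 °C
Reagents that add atoms: water, O; sodium chlorite, [Na+].[O-]Cl=O
Why: Acid-catalysed acetal hydrolysis followed in the same flask by Pinnick (Lindgren–Kraus) chlorite oxidation of the aldehyde, conditions mild enough for the coumarin lactone, the aryl ether and the three alkenes (HOCl is trapped by 2-methyl-2-butene), with no stereocentre involved.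

## Compound list

1 | (S)-(+)-carvone, (5S)-2-methyl-5-(prop-1-en-2-yl)cyclohex-2-en-1-one | C=C(C)[C@H]1CC=C(C)C(=O)C1 | starting material
2 | lithium dienolate of 1, lithium (3S)-6-methyl-3-(prop-1-en-2-yl)cyclohexa-1,5-dien-1-olate | C=C(C)[C@H]1CC=C(C)C(O[Li])=C1 | intermediate (not isolated)
3 | 6-methylcarvone, (5S)-2,6-dimethyl-5-(prop-1-en-2-yl)cyclohex-2-en-1-one (major trans 6R epimer drawn; the 6S epimer converges in step 2) | C=C(C)[C@H]1CC=C(C)C(=O)[C@@H]1C | intermediate
4 | 2-(2-bromoethyl)-1,3-dioxolane | BrCCC1OCCO1 | starting material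
5 | lithium enolate of 3, lithium (3R)-2,6-dimethyl-3-(prop-1-en-2-yl)cyclohexa-1,5-dien-1-olate | C=C(C)[C@H]1CC=C(C)C(O[Li])=C1C | intermediate (not isolated)
6 | (5R,6R)-6-[2-(1,3-dioxolan-2-yl)ethyl]-2,6-dimethyl-5-(prop-1-en-2-yl)cyclohex-2-en-1-one | C=C(C)[C@H]1CC=C(C)C(=O)[C@]1(C)CCC2OCCO2 | intermediate
7 | (3R,7R,8R)-8-[2-(1,3-dioxolan-2-yl)ethyl]-4,8-dimethyl-7-(prop-1-en-2-yl)-1-oxaspiro[2.5]oct-4-ene | C=C(C)[C@H]1CC=C(C)[C@]2(CO2)[C@]1(C)CCC3OCCO3 | intermediate
8 | [(1R,5R,6R)-6-[2-(1,3-dioxolan-2-yl)ethyl]-2,6-dimethyl-5-(prop-1-en-2-yl)cyclohex-2-en-1-yl]methanol | C=C(C)[C@H]1CC=C(C)[C@@H](CO)[C@]1(C)CCC2OCCO2 | intermediate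
9 | umbelliferone, 7-hydroxy-2H-chromen-2-one | Oc1ccc2ccc(=O)oc2c1 | starting material
10 | 7-{[(1R,5R,6R)-6-[2-(1,3-dioxolan-2-yl)ethyl]-2,6-dimethyl-5-(prop-1-en-2-yl)cyclohex-2-en-1-yl]methoxy}-2H-chromen-2-one | C=C(C)[C@H]1CC=C(C)[C@@H](COc2ccc3ccc(=O)oc3c2)[C@]1(C)CCC4OCCO4 | intermediate
11 | 3-[(1R,2R,6R)-1,3-dimethyl-2-{[(2-oxo-2H-chromen-7-yl)oxy]methyl}-6-(prop-1-en-2-yl)cyclohex-3-en-1-yl]propanal | C=C(C)[C@H]1CC=C(C)[C@@H](COc2ccc3ccc(=O)oc3c2)[C@]1(C)CCC=O | intermediate (not isolated)
12 | 3-[(1R,2R,6R)-1,3-dimethyl-2-{[(2-oxo-2H-chromen-7-yl)oxy]methyl}-6-(prop-1-en-2-yl)cyclohex-3-en-1-yl]propanoic acid | C=C(C)[C@H]1CC=C(C)[C@@H](COc2ccc3ccc(=O)oc3c2)[C@]1(C)CCC(=O)O | target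

## Step count and risks

Total step count: 6. Longest linear sequence: 6 steps from 1; compounds 4 and 9 are bought and used as such.

Most likely to fail, first: step 2, because an unactivated primary halide must alkylate a hindered tetrasubstituted enolate to build the quaternary centre. The fallback sets out from 3 and comes back at 6. The same enolate is alkylated with the far more reactive allyl bromide (LiN(i-Pr)2, THF, −78 → 0 °C), again anti to isopropenyl, to give (5R,6R)-2,6-dimethyl-6-(prop-2-en-1-yl)-5-(prop-1-en-2-yl)cyclohex-2-en-1-one F1. Its monosubstituted terminal alkene is then oxidised selectively by an aldehyde-selective (anti-Markovnikov) Wacker oxidation (PdCl2(PhCN)2, CuCl2·2H2O, AgNO2, O2, t-BuOH/MeNO2, 23 °C; the 1,1-disubstituted isopropenyl group and the enone are inert) to 3-[(1R,6R)-1,3-dimethyl-2-oxo-6-(prop-1-en-2-yl)cyclohex-3-en-1-yl]propanal F2. Acetalisation of the aldehyde alone with ethylene glycol (PPTS, benzene, reflux; the hindered conjugated ketone does not react) gives 6.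

Second: step 3, because the ketone is flanked by a quaternary carbon and the ylide can act as a base or decompose before it adds. The fallback sets out from 6 and comes back at 7. The smaller and more nucleophilic (phenylthio)methyllithium (PhSMe, n-BuLi, DABCO, THF; CeCl3, −78 °C) is added 1,2 from the same face to give (1R,5R,6R)-6-[2-(1,3-dioxolan-2-yl)ethyl]-2,6-dimethyl-1-[(phenylsulfanyl)methyl]-5-(prop-1-en-2-yl)cyclohex-2-en-1-ol F3. S-Methylation with Me3OBF4 (CH2Cl2, 0 °C) gives {[(1R,5R,6R)-6-[2-(1,3-dioxolan-2-yl)ethyl]-1-hydroxy-2,6-dimethyl-5-(prop-1-en-2-yl)cyclohex-2-en-1-yl]methyl}(methyl)phenylsulfonium tetrafluoroborate F4, which closes to epoxide 7 on treatment with aqueous NaOH.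

Third: step 4, because hydride might be delivered to the less hindered terminus C3 (giving the transposed allylic alcohol) or the palladium allyl might eliminate to a diene. The fallback sets out from 7 and comes back at 8. A Lewis-acid Meinwald rearrangement (MgBr2·OEt2, Et2O, 0 °C) shifts a hydride from C11 to C5 anti to the departing oxygen and gives the β,γ-unsaturated aldehyde (1R,5R,6R)-6-[2-(1,3-dioxolan-2-yl)ethyl]-2,6-dimethyl-5-(prop-1-en-2-yl)cyclohex-2-ene-1-carbaldehyde F5. If a C5 epimer mixture forms, brief treatment with Et3N equilibrates it toward this pseudo-equatorial isomer, which also corrects a wrong epoxide face from step 3, though conjugation of the alkene is a risk during that equilibration. Reduction with NaBH4 (MeOH, 0 °C) then gives 8.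

Further compounds
F1 | step 2 | (5R,6R)-2,6-dimethyl-6-(prop-2-en-1-yl)-5-(prop-1-en-2-yl)cyclohex-2-en-1-one | C=C(C)[C@H]1CC=C(C)C(=O)[C@]1(C)CC=C
F2 | step 2 | 3-[(1R,6R)-1,3-dimethyl-2-oxo-6-(prop-1-en-2-yl)cyclohex-3-en-1-yl]propanal | C=C(C)[C@H]1CC=C(C)C(=O)[C@]1(C)CCC=O
F3 | step 3 | (1R,5R,6R)-6-[2-(1,3-dioxolan-2-yl)ethyl]-2,6-dimethyl-1-[(phenylsulfanyl)methyl]-5-(prop-1-en-2-yl)cyclohex-2-en-1-ol | C=C(C)[C@H]1CC=C(C)[C@](O)(CSc2ccccc2)[C@]1(C)CCC3OCCO3
F4 | step 3 | {[(1R,5R,6R)-6-[2-(1,3-dioxolan-2-yl)ethyl]-1-hydroxy-2,6-dimethyl-5-(prop-1-en-2-yl)cyclohex-2-en-1-yl]methyl}(methyl)phenylsulfonium tetrafluoroborate | C=C(C)[C@H]1CC=C(C)[C@](O)(C[S+](C)c2ccccc2)[C@]1(C)CCC3OCCO3.F[B-](F)(F)F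
F5 | step 4 | (1R,5R,6R)-6-[2-(1,3-dioxolan-2-yl)ethyl]-2,6-dimethyl-5-(prop-1-en-2-yl)cyclohex-2-ene-1-carbaldehyde | C=C(C)[C@H]1CC=C(C)[C@@H](C=O)[C@]1(C)CCC3OCCO3
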